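**Plan**
- Retrosynthesis: ring B (carbocycle C4a–C5–C6–C7–C8–C8a) is cut at C7–C8 and C4a–C5. This leaves a ketone unit C5–C6–C7 and the 2-pyranone (ring A); the two are joined on paper through an enol-ester tether O(C6)–C8, which is cut next.
- Enabling feature: C6 is a ketone flanked by two α-carbons (C5, C7), and ring B is a cyclic 2-methyl-1,3-dione fused to ring A. In ring A, C4a is a vinylogous acyl carbon that can carry a leaving group and C8a bears the acyl carbon C8, so an α,α′-bis-nucleophile meets a 1,3-bis-electrophile.
- Forward: ring A is bought as triacetic acid lactone and given C8 (acid chloride) and a phenoxy leaving group at C4. The farnesyl ketone is made as an α-methylene ketone; conjugate reduction gives the C5 enolate, which is stored as the enol ester. Ring B is closed last, both C–C bonds in one carbene-catalysed operation.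
- Stereochemistry: the only stereocentre (C5, S) is created in the key step under control of a chiral triazolylidene; both (E)-alkenes come from (2E,6E)-farnesyl bromide.

Key step: step 8

Assumption: the sense of induction of the carbene on this substrate class cannot be taken from precedent. The catalyst meant is the enantiomer that leads from the (Z)-enol ester to the (S) centre; both mirror images are equally available.

**Step 1**
Reactants: 1 diethyl (2-oxobutyl)phosphonate; 2 (2E,6E)-farnesyl bromide
Product: 3 diethyl [(6E,10E)-7,11,15-trimethyl-3-oxohexadeca-6,10,14-trien-4-yl]phosphonate (racemic)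
Conditions: NaH, THF, 0 °C; then 2, 0 °C to rt
Reagents that add atoms: none
Why: C-alkylation (SN2 at the primary allylic bromide) of the β-ketophosphonate sodium enolate at the carbon between P=O and C=O puts the farnesyl group on the future C5 and keeps the alkene geometry.

**Step 2**
Reactants: 3 diethyl [(6E,10E)-7,11,15-trimethyl-3-oxohexadeca-6,10,14-trien-4-yl]phosphonate
Product: 4 (6E,10E)-7,11,15-trimethyl-4-methylidenehexadeca-6,10,14-trien-3-one
Conditions: 37% aq. HCHO, K2CO3, THF–H2O, rt
Reagents that add atoms: formaldehyde, C=O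
Why: Horner–Wadsworth–Emmons olefination with formaldehyde gives the α-methylene ketone, whose new CH2 becomes the C5 methyl group.

**Step 3**
Reactants: 5 4-hydroxy-6-methyl-2H-pyran-2-one (triacetic acid lactone)
Product: 6 4-chloro-6-methyl-2-oxo-2H-pyran-3-carbaldehyde
Conditions: POCl3, DMF, 0 to 60 °C; then ice–water
Reagents that add atoms: N,N-dimethylformamide, CN(C)C=O; phosphoryl chloride, O=P(Cl)(Cl)Cl; water, O
Why: Vilsmeier–Haack reaction formylates the nucleophilic C3 of the 4-hydroxypyranone and replaces the vinylogous-acid OH at C4 by chloride, as with 4-hydroxycoumarin.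

**Step 4**
Reactants: 6 4-chloro-6-methyl-2-oxo-2H-pyran-3-carbaldehyde
Product: 7 6-methyl-2-oxo-4-phenoxy-2H-pyran-3-carbaldehyde
Conditions: PhOH, K2CO3, acetone, 0 °C to rt
Reagents that add atoms: phenol, Oc1ccccc1
Why: nucleophilic vinylic substitution (addition–elimination) at the doubly activated C4 installs phenoxy, a leaving group that later acts as internal base and is less prone than chloride to displacement by the carbene.

**Step 5**
Reactants: 7 6-methyl-2-oxo-4-phenoxy-2H-pyran-3-carbaldehyde
Product: 8 6-methyl-2-oxo-4-phenoxy-2H-pyran-3-carboxylic acid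
Conditions: NaClO2, NaH2PO4, 2-methyl-2-butene, t-BuOH–H2O, 0 °C to rt
Reagents that add atoms: sodium chlorite, [Na+].[O-]Cl=O
Why: Pinnick oxidation converts the aldehyde into the acid under buffered conditions that should leave the vinylogous aryl ester and the pyranone intact.

**Step 6**
Reactants: 8 6-methyl-2-oxo-4-phenoxy-2H-pyran-3-carboxylic acid
Product: 9 6-methyl-2-oxo-4-phenoxy-2H-pyran-3-carbonyl chloride
Conditions: (COCl)2, DMF (cat.), CH2Cl2, 0 °C to rt
Reagents that add atoms: oxalyl chloride, O=C(Cl)C(=O)Cl
Why: acid chloride formation through the Vilsmeier-type chloroiminium activator is standard for aryl-type acids; the product is used crude.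

**Step 7**
Reactants: 4 (6E,10E)-7,11,15-trimethyl-4-methylidenehexadeca-6,10,14-trien-3-one; 9 6-methyl-2-oxo-4-phenoxy-2H-pyran-3-carbonyl chloride
Product: 11 (3Z,6E,10E)-4,7,11,15-tetramethylhexadeca-3,6,10,14-tetraen-3-yl 6-methyl-2-oxo-4-phenoxy-2H-pyran-3-carboxylate, via lithium enolate 10 (not isolated)
Conditions: LiBH(s-Bu)3 (L-Selectride), THF, −78 °C; then DMPU, 9, −78 to −30 °C; pH 7 buffer
Reagents that add atoms: none
Why: conjugate (1,4) hydride reduction of the α-methylene ketone generates the more substituted (C5) enolate regiospecifically and O-acylation of this hindered tetrasubstituted enolate gives the enol ester (reductive enolate generation/O-acylation); hydride delivery to the s-trans enone is expected to place the farnesylmethyl group cis to oxygen, i.e. (Z), and the minor geometric isomer is to be removed by chromatography.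

**Step 8**
Reactants: 11 (3Z,6E,10E)-4,7,11,15-tetramethylhexadeca-3,6,10,14-tetraen-3-yl 6-methyl-2-oxo-4-phenoxy-2H-pyran-3-carboxylate
Product: 14 (5S)-8-hydroxy-3,5,7-trimethyl-5-[(2E,6E)-3,7,11-trimethyldodeca-2,6,10-trien-1-yl]-1H-isochromene-1,6(5H)-dione (5-farnesyl-isochromene), via acyl azolium enolate ion pair 12 (not isolated), via C5-linked acyl azolium phenoxide 13 (not isolated)
Conditions: cis-2-mesityl-5a,10b-dihydro-4H,6H-indeno[2,1-b][1,2,4]triazolo[4,3-d][1,4]oxazin-2-ium chloride (15 mol%, of the handedness that delivers (5S)-14), Cs2CO3 (2.2 equiv), 4 Å molecular sieves, THF, 0 °C to rt; then cold 0.5 M aq. HCl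
Reagents that add atoms: none
Why: Proposed new method: the free triazolylidene adds to the enol-ester carbonyl C8 and expels the tetrasubstituted enolate (ion pair 12); the enolate carbon C5 then attacks C4a, the β-carbon of the α,β-unsaturated acyl azolium, loss of phenoxide restores the pyranone (13), and phenoxide/carbonate enolises the new ketone towards C7 (C5 is now quaternary) so that the acyl azolium acylates C7, releasing the carbene and the product as its caesium enolate. The closest known reaction type is the carbene-catalysed rearrangement of α,β-unsaturated enol esters to dihydropyranones (recombination of an enolate with an unsaturated acyl azolium by Michael addition and acyl transfer), extended here by a β-leaving group and by C- instead of O-acyl transfer at the end. Ring B closes in the last event by a 6-(enolendo)-exo-trig C-acylation (Dieckmann type), the first C–C bond being made inside the ion pair, formally a Coates–Claisen-type shift through the six-membered array C5=C6–O···C8–C8a=C4a. C5 is set when the C5–C4a bond forms: the indane-fused backbone of the catalyst screens one face of the C8a=C4a bond and, with the enolate oxygen held at the acyl carbon, the (Z) geometry fixes which enolate face is presented, so the catalyst's handedness is expected to decide the configuration at C5. The step needs carbene attack at C8 rather than at C4a or C6 of the pyranone (hence phenoxy instead of chloride and the activated enol ester), C- rather than O-bonding of the enolate at C4a (return to C8 only regenerates 11), and C7- rather than O-acylation at the end, which should follow because O-acylation to the enol lactone is reversible under the catalyst while the C-acylated vinylogous acid is removed irreversibly as its enolate.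

**Compound list**
1 | diethyl (2-oxobutyl)phosphonate | CCC(=O)CP(=O)(OCC)OCC | starting material
2 | (2E,6E)-farnesyl bromide | CC(C)=CCC/C(C)=C/CC/C(C)=C/CBr | starting material
3 | diethyl [(6E,10E)-7,11,15-trimethyl-3-oxohexadeca-6,10,14-trien-4-yl]phosphonate (racemic) | CCC(=O)C(C/C=C(\C)CC/C=C(\C)CCC=C(C)C)P(=O)(OCC)OCC | intermediate
4 | (6E,10E)-7,11,15-trimethyl-4-methylidenehexadeca-6,10,14-trien-3-one | CCC(=O)C(=C)C/C=C(\C)CC/C=C(\C)CCC=C(C)C | intermediate
5 | 4-hydroxy-6-methyl-2H-pyran-2-one (triacetic acid lactone) | Cc1cc(O)cc(=O)o1 | starting material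
6 | 4-chloro-6-methyl-2-oxo-2H-pyran-3-carbaldehyde | Cc1cc(Cl)c(C=O)c(=O)o1 | intermediate
7 | 6-methyl-2-oxo-4-phenoxy-2H-pyran-3-carbaldehyde | Cc1cc(Oc2ccccc2)c(C=O)c(=O)o1 | intermediate
8 | 6-methyl-2-oxo-4-phenoxy-2H-pyran-3-carboxylic acid | Cc1cc(Oc2ccccc2)c(C(=O)O)c(=O)o1 | intermediate
9 | 6-methyl-2-oxo-4-phenoxy-2H-pyran-3-carbonyl chloride | Cc1cc(Oc2ccccc2)c(C(=O)Cl)c(=O)o1 | intermediate
10 | lithium (3Z,6E,10E)-4,7,11,15-tetramethylhexadeca-3,6,10,14-tetraen-3-olate | CC/C([O-])=C(\C)C/C=C(\C)CC/C=C(\C)CCC=C(C)C.[Li+] | intermediate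
11 | (3Z,6E,10E)-4,7,11,15-tetramethylhexadeca-3,6,10,14-tetraen-3-yl 6-methyl-2-oxo-4-phenoxy-2H-pyran-3-carboxylate | CC/C(OC(=O)c1c(Oc2ccccc2)cc(C)oc1=O)=C(\C)C/C=C(\C)CC/C=C(\C)CCC=C(C)C | intermediate
12 | cis-2-mesityl-1-(6-methyl-2-oxo-4-phenoxy-2H-pyran-3-carbonyl)-5a,10b-dihydro-4H,6H-indeno[2,1-b][1,2,4]triazolo[4,3-d][1,4]oxazin-2-ium (3Z,6E,10E)-4,7,11,15-tetramethylhexadeca-3,6,10,14-tetraen-3-olate (acyl azolium enolate ion pair; catalyst stereocentres left unspecified in the SMILES of 12 and 13) | Cc1cc(Oc2ccccc2)c(C(=O)c2[n+](-c3c(C)cc(C)cc3C)nc3COC4Cc5ccccc5C4n23)c(=O)o1.CC/C([O-])=C(\C)C/C=C(\C)CC/C=C(\C)CCC=C(C)C | intermediate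
13 | cis-2-mesityl-1-{6-methyl-2-oxo-4-[(4S,6E,10E)-4,7,11,15-tetramethyl-3-oxohexadeca-6,10,14-trien-4-yl]-2H-pyran-3-carbonyl}-5a,10b-dihydro-4H,6H-indeno[2,1-b][1,2,4]triazolo[4,3-d][1,4]oxazin-2-ium phenoxide | CCC(=O)[C@@](C)(C/C=C(\C)CC/C=C(\C)CCC=C(C)C)c1cc(C)oc(=O)c1C(=O)c1[n+](-c2c(C)cc(C)cc2C)nc2COC3Cc4ccccc4C3n12.[O-]c1ccccc1 | intermediate
14 | (5S)-8-hydroxy-3,5,7-trimethyl-5-[(2E,6E)-3,7,11-trimethyldodeca-2,6,10-trien-1-yl]-1H-isochromene-1,6(5H)-dione (5-farnesyl-isochromene) | CC(C)=CCC/C(C)=C/CC/C(C)=C/C[C@]1(C)C(=O)C(C)=C(O)c2c1cc(C)oc2=O | target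

**Step count**
Total steps: 8. Longest linear sequence: 6 (steps 3, 4, 5, 6, 7, 8, from triacetic acid lactone).

**Steps most likely to fail**

Step 8 (Proposed new method). The carbene may attack the pyranone ring (C4a or C6) instead of C8. The released enolate may bond through oxygen instead of C5. The cascade may stall at the O-acylated enol lactone. Facial selectivity may be weak. The fallback uses known chemistry, sets out from 4 and 9 and returns at 14; it gives up catalytic induction and obtains the single enantiomer by resolution. Acid chloride 9 is treated with MeOH and pyridine in CH2Cl2 to give methyl 6-methyl-2-oxo-4-phenoxy-2H-pyran-3-carboxylate F1. Lithium enolate 10, made from 4 with LiBH(s-Bu)3 as in step 7, is added to F1 in THF at −78 to 0 °C; addition–elimination at C4 with loss of phenoxide should give racemic methyl 6-methyl-2-oxo-4-[(6E,10E)-4,7,11,15-tetramethyl-3-oxohexadeca-6,10,14-trien-4-yl]-2H-pyran-3-carboxylate F2. Dieckmann cyclisation of F2 with t-BuOK in THF at 0 °C should give racemic 5-farnesyl-isochromene F3. The acidic enol is resolved by crystallising the 1-phenylethylammonium salt of the (S) acid F4 (one enantiomer of the amine is used, whichever crystallises with the (S) acid). Cold dilute HCl then liberates 14.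

Step 7. The acid chloride may react at carbon of the enolate or suffer addition–elimination at C4 instead of O-acylation. The enolate may add to unreduced enone and oligomerise. The borane-bound enolate may react sluggishly. Geometric control of the enol double bond may be incomplete. The fallback sets out from 4 and returns at 11. 1,4-Hydrosilylation of 4 with PhMe2SiH and catalytic [(Ph3P)CuH]6 in toluene should give the isolable dimethyl(phenyl){[(3Z,6E,10E)-4,7,11,15-tetramethylhexadeca-3,6,10,14-tetraen-3-yl]oxy}silane F5, on which the geometric isomers can be separated. MeLi in THF regenerates enolate 10 free of borane, and 9 with DMPU then gives 11.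

Step 2. The α-methylene ketone may polymerise or undergo hetero-Diels–Alder dimerisation during the olefination or on handling. The fallback avoids the enone, sets out from 2 and returns at 10 and then 11. 2,6-Di-tert-butyl-4-methylphenyl propanoate F6 is made from the phenol, n-BuLi and propanoyl chloride. It is deprotonated with LiN(i-Pr)2 in THF at −78 °C and alkylated with 2 to give racemic 2,6-di-tert-butyl-4-methylphenyl (4E,8E)-2,5,9,13-tetramethyltetradeca-4,8,12-trienoate F7. EtLi (2 equiv) in THF at −78 to 0 °C deprotonates F7; the ester enolate ejects the aryloxide to give the ketene (4E,8E)-2,5,9,13-tetramethyltetradeca-1,4,8,12-tetraen-1-one F8 in situ. A second EtLi adds to F8 in the ketene plane from the side of the smaller methyl group, which should give the (Z)-enolate 10; acylation with 9 as in step 7 gives 11.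

**Further compounds**
F1 | step 8 | methyl 6-methyl-2-oxo-4-phenoxy-2H-pyran-3-carboxylate | COC(=O)c1c(Oc2ccccc2)cc(C)oc1=O
F2 | step 8 | methyl 6-methyl-2-oxo-4-[(6E,10E)-4,7,11,15-tetramethyl-3-oxohexadeca-6,10,14-trien-4-yl]-2H-pyran-3-carboxylate (racemic) | CCC(=O)C(C)(C/C=C(\C)CC/C=C(\C)CCC=C(C)C)c1cc(C)oc(=O)c1C(=O)OC
F3 | step 8 | racemic 8-hydroxy-3,5,7-trimethyl-5-[(2E,6E)-3,7,11-trimethyldodeca-2,6,10-trien-1-yl]-1H-isochromene-1,6(5H)-dione | CC(C)=CCC/C(C)=C/CC/C(C)=C/CC1(C)C(=O)C(C)=C(O)c2c1cc(C)oc2=O
F4 | step 8 | 1-phenylethylammonium salt of 14 (amine stereocentre left unspecified in the SMILES) | CC([NH3+])c1ccccc1.CC(C)=CCC/C(C)=C/CC/C(C)=C/C[C@]1(C)C(=O)C(C)=C([O-])c2c1cc(C)oc2=O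
F5 | step 7 | dimethyl(phenyl){[(3Z,6E,10E)-4,7,11,15-tetramethylhexadeca-3,6,10,14-tetraen-3-yl]oxy}silane | CC/C(O[Si](C)(C)c1ccccc1)=C(\C)C/C=C(\C)CC/C=C(\C)CCC=C(C)C
F6 | step 2 | 2,6-di-tert-butyl-4-methylphenyl propanoate | CCC(=O)Oc1c(C(C)(C)C)cc(C)cc1C(C)(C)C
F7 | step 2 | 2,6-di-tert-butyl-4-methylphenyl (4E,8E)-2,5,9,13-tetramethyltetradeca-4,8,12-trienoate (racemic) | CC(C/C=C(\C)CC/C=C(\C)CCC=C(C)C)C(=O)Oc1c(C(C)(C)C)cc(C)cc1C(C)(C)C
F8 | step 2 | (4E,8E)-2,5,9,13-tetramethyltetradeca-1,4,8,12-tetraen-1-one (ketene, formed in situ) | CC(C/C=C(\C)CC/C=C(\C)CCC=C(C)C)=C=O
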